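**Retrosynthetic overview**

1. Target ⇒ final desilylation, acetylation, hydroxyl-directed epoxidation (the only ring made, step 16), Luche reduction and SN2 introduction of the C1 angelate on a carvone-type enone.
2. C8 carbinol ⇒ Evans–Saksena anti-reduction of a β-hydroxy α-methylene ketone, directed by the C10 hydroxyl bought with L-malic acid.
3. C8 ketone ⇒ allylic oxidation and decarboxylation of the Ireland–Claisen acid.
4. Key C8–C9 bond ⇒ Ireland–Claisen [3,3]-sigmatropic rearrangement of the ester made from (R)-10-chlorocarvone and a malic-acid-derived C5 acid.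
5. The cyclohexene ring and C6 come intact from (R)-carvone.

Convention (one line): bisabolane numbering is used from compound 14 on (ring C1–C6, C6 carries C7, C3 carries the ring methyl; C7(=C14), C8, C9, C10, C11(CH3)2); β = same ring face as the C6–C7 bond, α = opposite; angeloyl = (Z)-2-methylbut-2-enoyl; the CIP label of C6 changes from R to S once C1 bears oxygen although no bond at C6 is touched.

**Route**

Step 1
Reactants: 1 L-malic acid
Product: 2 (S)-2-(2,2-dimethyl-5-oxo-1,3-dioxolan-4-yl)acetic acid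
Conditions: 2,2-dimethoxypropane, TsOH·H2O (cat.), CH2Cl2, rt
Reagents that add atoms: 2,2-dimethoxypropane COC(C)(C)OC
Why: Acid-catalysed acetalisation takes the α-hydroxy acid unit into the five-membered dioxolanone and leaves the β-carboxyl free, without touching the stereocentre (later C10).

Step 2
Reactants: 2 (S)-2-(2,2-dimethyl-5-oxo-1,3-dioxolan-4-yl)acetic acid
Product: 4 (S)-4-hydroxy-5,5-dimethyloxolan-2-one, via dihydroxy acid 3 (not isolated)
Conditions: MeMgBr (5 equiv), THF, −20 °C to rt; then 2 M HCl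
Reagents that add atoms: methylmagnesium bromide C[Mg]Br
Why: Double Grignard addition to the activated dioxolanone carbonyl (the free acid is masked as its magnesium carboxylate) builds the C11 carbinol, and acid work-up lactonises; the stereocentre is not involved.

Step 3
Reactants: 4 (S)-4-hydroxy-5,5-dimethyloxolan-2-one
Product: 7 (S)-4-methyl-3,4-bis(triethylsilyloxy)pentanoic acid, via lithium carboxylate 5 (not isolated), via silyl ester 6 (not isolated)
Conditions: LiOH·H2O, THF/H2O, rt, evaporate; Et3SiOTf, 2,6-lutidine, CH2Cl2, 0 °C; then H2O/THF, pH 5 buffer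
Reagents that add atoms: lithium hydroxide [Li+].[OH-]; triethylsilyl trifluoromethanesulfonate CC[Si](CC)(CC)OS(=O)(=O)C(F)(F)F
Why: Saponification opens the lactone, silyl ether formation caps both hydroxyls, and the labile silyl ester is hydrolysed on aqueous work-up.

Step 4
Reactants: 8 (R)-carvone
Product: 9 (5R)-5-(3-chloroprop-1-en-2-yl)-2-methylcyclohex-2-en-1-one [(R)-10-chlorocarvone]
Conditions: Ca(OCl)2, solid CO2, CH2Cl2/H2O, 0 °C
Reagents that add atoms: calcium hypochlorite [Ca+2].[O-]Cl.[O-]Cl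
Why: Ene-type allylic chlorination by HOCl attacks only the electron-rich isopropenyl alkene (the enone alkene is inert) and removes a methyl hydrogen.

Step 5
Reactants: 9 (R)-10-chlorocarvone; 7 (S)-4-methyl-3,4-bis(triethylsilyloxy)pentanoic acid
Product: 11 2-[(1R)-4-methyl-5-oxocyclohex-3-en-1-yl]prop-2-en-1-yl (3S)-4-methyl-3,4-bis(triethylsilyloxy)pentanoate, via cesium carboxylate 10 (not isolated)
Conditions: Cs2CO3, NaI (cat.), DMF, rt
Reagents that add atoms: none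
Why: SN2 O-alkylation of the cesium carboxylate by the primary allylic chloride gives the allyl ester under non-enolising conditions.

Step 6
Reactants: 11 2-[(1R)-4-methyl-5-oxocyclohex-3-en-1-yl]prop-2-en-1-yl (3S)-4-methyl-3,4-bis(triethylsilyloxy)pentanoate
Product: 14 (6R,10S)-9-carboxy-10,11-bis(triethylsilyloxy)bisabola-3,7(14)-dien-2-one (C9 epimers), via bis-silyl ketene acetal 12 (not isolated), via rearranged silyl ester 13 (not isolated)
Conditions: LiN(iPr)2 (2.5 equiv), Me3SiCl/Et3N, THF, −78 °C to rt; then 1 M HCl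
Reagents that add atoms: none
Why: Ireland–Claisen rearrangement, the [3,3]-sigmatropic shift of the silyl ketene acetal through a chair transition state, forges the C8–C9 bond and regenerates the 7(14)-methylene while the ring ketone is parked as its silyl dienol ether; the C9 epimers are inconsequential because C9 becomes CH2 in step 8.

Step 7
Reactants: 14 (6R,10S)-9-carboxy-10,11-bis(triethylsilyloxy)bisabola-3,7(14)-dien-2-one
Product: 15 (6R,10S)-9-carboxy-8-hydroxy-10,11-bis(triethylsilyloxy)bisabola-3,7(14)-dien-2-one (C8/C9 epimers)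
Conditions: SeO2 (0.5 equiv), t-BuOOH, CH2Cl2, rt
Reagents that add atoms: tert-butyl hydroperoxide CC(C)(C)OO
Why: Sharpless SeO2/t-BuOOH allylic oxidation (ene reaction, then [2,3]-sigmatropic shift of the allylseleninic acid) is expected to hydroxylate the side-chain allylic CH2 (C8) and spare the ring methine, as it does for ring-bound isopropenyl groups; the C8 configuration is irrelevant here.

Step 8
Reactants: 15 (6R,10S)-9-carboxy-8-hydroxy-10,11-bis(triethylsilyloxy)bisabola-3,7(14)-dien-2-one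
Product: 17 (6R,10S)-10,11-bis(triethylsilyloxy)bisabola-3,7(14)-diene-2,8-dione, via β-keto acid 16 (not isolated)
Conditions: Dess–Martin periodinane, pyridine, CH2Cl2, 0 °C to 35 °C
Reagents that add atoms: none
Why: Dess–Martin oxidation gives a β-keto acid that loses CO2 through the usual six-membered transition state, leaving the α-methylene ketone with C9 as CH2.

Step 9
Reactants: 17 (6R,10S)-10,11-bis(triethylsilyloxy)bisabola-3,7(14)-diene-2,8-dione
Product: 18 (6R,10S)-10-hydroxy-11-(triethylsilyloxy)bisabola-3,7(14)-diene-2,8-dione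
Conditions: PPTS (cat.), MeOH/CH2Cl2, 0 °C
Reagents that add atoms: none
Why: Acid-catalysed methanolysis removes the secondary triethylsilyl ether much faster than the tertiary one (selective deprotection).

Step 10
Reactants: 18 (6R,10S)-10-hydroxy-11-(triethylsilyloxy)bisabola-3,7(14)-diene-2,8-dione
Product: 19 (6R,8S,10S)-8,10-dihydroxy-11-(triethylsilyloxy)bisabola-3,7(14)-dien-2-one
Conditions: Me4NBH(OAc)3, MeCN/AcOH, −30 °C
Reagents that add atoms: none
Why: Evans–Saksena reduction delivers hydride intramolecularly from the C10-alkoxyborohydride through a chair transition state, giving the 1,3-anti diol and so setting C8 (S) from C10; the ring enone has no directing hydroxyl and is untouched.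

Step 11
Reactants: 19 (6R,8S,10S)-8,10-dihydroxy-11-(triethylsilyloxy)bisabola-3,7(14)-dien-2-one
Product: 20 (6R,8S,10S)-8-angeloyloxy-10-hydroxy-11-(triethylsilyloxy)bisabola-3,7(14)-dien-2-one
Conditions: angelic acid, 2,4,6-trichlorobenzoyl chloride, Et3N, toluene, rt; then 19, 60 °C
Reagents that add atoms: angelic acid C/C=C(/C)C(=O)O
Why: Yamaguchi-type esterification through the mixed anhydride acylates the allylic 8-OH, because the 10-OH is neopentylic and flanked by the bulky silyl ether, and these DMAP-free conditions keep the Z geometry of the angelate.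

Step 12
Reactants: 20 (6R,8S,10S)-8-angeloyloxy-10-hydroxy-11-(triethylsilyloxy)bisabola-3,7(14)-dien-2-one
Product: 21 (6R,8S,10S)-8-angeloyloxy-10,11-bis(triethylsilyloxy)bisabola-3,7(14)-dien-2-one
Conditions: Et3SiOTf, 2,6-lutidine, CH2Cl2, −78 °C
Reagents that add atoms: triethylsilyl trifluoromethanesulfonate CC[Si](CC)(CC)OS(=O)(=O)C(F)(F)F
Why: Silyl ether formation with the reactive triflate protects the hindered 10-OH before the enolate and triflation steps.

Step 13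
Reactants: 21 (6R,8S,10S)-8-angeloyloxy-10,11-bis(triethylsilyloxy)bisabola-3,7(14)-dien-2-one
Product: 23 (6S,8S,10S)-8-angeloyloxy-1α-hydroxy-10,11-bis(triethylsilyloxy)bisabola-3,7(14)-dien-2-one, via lithium enolate 22 (not isolated)
Conditions: LiN(iPr)2 (1.1 equiv), THF, −78 °C; then (±)-3-phenyl-2-(phenylsulfonyl)oxaziridine; aq NH4Cl
Reagents that add atoms: (±)-3-phenyl-2-(phenylsulfonyl)oxaziridine O=S(=O)(c1ccccc1)N1OC1c1ccccc1
Why: Kinetic α'-deprotonation of the enone (far more acidic than the ester) and Davis hydroxylation of the enolate anti to the C6 side chain give the trans (1α) alcohol, as known for carvone itself.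

Step 14
Reactants: 23 (6S,8S,10S)-8-angeloyloxy-1α-hydroxy-10,11-bis(triethylsilyloxy)bisabola-3,7(14)-dien-2-one
Product: 25 (6S,8S,10S)-1β,8-bis(angeloyloxy)-10,11-bis(triethylsilyloxy)bisabola-3,7(14)-dien-2-one, via triflate 24 (not isolated)
Conditions: Tf2O, pyridine, CH2Cl2, −78 to −20 °C; then CsO2CC(CH3)=CHCH3 (cesium angelate), 18-crown-6, toluene, 0 °C to rt
Reagents that add atoms: cesium (Z)-2-methylbut-2-enoate [Cs+].[O-]C(=O)/C(C)=C\C
Why: Triflation and SN2 displacement by angelate at the activated α-keto carbon inverts C1, placing the ester cis (β) to the C6 side chain without exposing the angelate to isomerising conditions.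

Step 15
Reactants: 25 (6S,8S,10S)-1β,8-bis(angeloyloxy)-10,11-bis(triethylsilyloxy)bisabola-3,7(14)-dien-2-one
Product: 26 (6S,8S,10S)-1β,8-bis(angeloyloxy)-10,11-bis(triethylsilyloxy)bisabola-3,7(14)-dien-2β-ol
Conditions: NaBH4, CeCl3·7H2O, MeOH, −78 °C
Reagents that add atoms: none
Why: Luche 1,2-reduction with axial hydride attack anti to the axial 1β-acyloxy group gives the equatorial 2β-alcohol (all-cis with C1 and C6).

Step 16
Reactants: 26 (6S,8S,10S)-1β,8-bis(angeloyloxy)-10,11-bis(triethylsilyloxy)bisabola-3,7(14)-dien-2β-ol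
Product: 27 (6S,8S,10S)-1β,8-bis(angeloyloxy)-3β,4β-epoxy-10,11-bis(triethylsilyloxy)bisabol-7(14)-en-2β-ol
Conditions: VO(acac)2 (5 mol%), t-BuOOH, CH2Cl2, 0 °C to rt
Reagents that add atoms: tert-butyl hydroperoxide CC(C)(C)OO
Why: Hydroxyl-directed vanadium-catalysed epoxidation delivers oxygen to the ring alkene syn to the allylic 2β-OH and so sets C3 and C4, while the other alkenes lack a directing hydroxyl or are electron-poor.

Step 17
Reactants: 27 (6S,8S,10S)-1β,8-bis(angeloyloxy)-3β,4β-epoxy-10,11-bis(triethylsilyloxy)bisabol-7(14)-en-2β-ol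
Product: 28 (6S,8S,10S)-2β-acetoxy-1β,8-bis(angeloyloxy)-3β,4β-epoxy-10,11-bis(triethylsilyloxy)bisabol-7(14)-ene
Conditions: Ac2O, pyridine, DMAP (cat.), CH2Cl2, 0 °C
Reagents that add atoms: acetic anhydride CC(=O)OC(C)=O
Why: Acetylation (esterification) of the only free hydroxyl.

Step 18
Reactants: 28 (6S,8S,10S)-2β-acetoxy-1β,8-bis(angeloyloxy)-3β,4β-epoxy-10,11-bis(triethylsilyloxy)bisabol-7(14)-ene
Product: 29 (1R,2R,3S,4S,6S,8S,10S)-2-acetoxy-1,8-bis(angeloyloxy)-3,4-epoxybisabol-7(14)-ene-10,11-diol (CNP0221749.1)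
Conditions: HF·pyridine, pyridine, THF, 0 °C to rt
Reagents that add atoms: none
Why: Buffered fluoride desilylation frees the 10- and 11-hydroxyls without touching the esters or the epoxide.

**Compound list**

1 | L-malic acid [(S)-2-hydroxybutanedioic acid] | OC(=O)C[C@H](O)C(=O)O | starting material
2 | (S)-2-(2,2-dimethyl-5-oxo-1,3-dioxolan-4-yl)acetic acid | OC(=O)C[C@@H]1OC(C)(C)OC1=O | intermediate
3 | (S)-3,4-dihydroxy-4-methylpentanoic acid (not isolated) | OC(=O)C[C@H](O)C(C)(C)O | intermediate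
4 | (S)-4-hydroxy-5,5-dimethyloxolan-2-one | O=C1C[C@H](O)C(C)(C)O1 | intermediate
5 | lithium (S)-3,4-dihydroxy-4-methylpentanoate (not isolated) | [Li+].[O-]C(=O)C[C@H](O)C(C)(C)O | intermediate
6 | triethylsilyl (S)-4-methyl-3,4-bis(triethylsilyloxy)pentanoate (not isolated) | CC[Si](CC)(CC)OC(=O)C[C@H](O[Si](CC)(CC)CC)C(C)(C)O[Si](CC)(CC)CC | intermediate
7 | (S)-4-methyl-3,4-bis(triethylsilyloxy)pentanoic acid | OC(=O)C[C@H](O[Si](CC)(CC)CC)C(C)(C)O[Si](CC)(CC)CC | intermediate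
8 | (R)-carvone [(5R)-2-methyl-5-(prop-1-en-2-yl)cyclohex-2-en-1-one] | C=C(C)[C@@H]1CC=C(C)C(=O)C1 | starting material
9 | (R)-10-chlorocarvone [(5R)-5-(3-chloroprop-1-en-2-yl)-2-methylcyclohex-2-en-1-one] | C=C(CCl)[C@@H]1CC=C(C)C(=O)C1 | intermediate
10 | cesium (S)-4-methyl-3,4-bis(triethylsilyloxy)pentanoate (not isolated) | [Cs+].[O-]C(=O)C[C@H](O[Si](CC)(CC)CC)C(C)(C)O[Si](CC)(CC)CC | intermediate
11 | 2-[(1R)-4-methyl-5-oxocyclohex-3-en-1-yl]prop-2-en-1-yl (3S)-4-methyl-3,4-bis(triethylsilyloxy)pentanoate | C=C(COC(=O)C[C@H](O[Si](CC)(CC)CC)C(C)(C)O[Si](CC)(CC)CC)[C@@H]1CC=C(C)C(=O)C1 | intermediate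
12 | O-trimethylsilyl ketene acetal of 11 with the ring ketone as its trimethylsilyl dienol ether (not isolated) | C=C(COC(O[Si](C)(C)C)=C[C@H](O[Si](CC)(CC)CC)C(C)(C)O[Si](CC)(CC)CC)[C@@H]1CC=C(C)C(O[Si](C)(C)C)=C1 | intermediate
13 | trimethylsilyl ester of 14 with the ring ketone still as trimethylsilyl dienol ether, C9 epimers (not isolated) | C=C(CC(C(=O)O[Si](C)(C)C)[C@H](O[Si](CC)(CC)CC)C(C)(C)O[Si](CC)(CC)CC)[C@@H]1CC=C(C)C(O[Si](C)(C)C)=C1 | intermediate
14 | (6R,10S)-9-carboxy-10,11-bis(triethylsilyloxy)bisabola-3,7(14)-dien-2-one, C9 epimers | C=C(CC(C(=O)O)[C@H](O[Si](CC)(CC)CC)C(C)(C)O[Si](CC)(CC)CC)[C@@H]1CC=C(C)C(=O)C1 | intermediate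
15 | (6R,10S)-9-carboxy-8-hydroxy-10,11-bis(triethylsilyloxy)bisabola-3,7(14)-dien-2-one, C8/C9 epimers | C=C(C(O)C(C(=O)O)[C@H](O[Si](CC)(CC)CC)C(C)(C)O[Si](CC)(CC)CC)[C@@H]1CC=C(C)C(=O)C1 | intermediate
16 | (6R,10S)-9-carboxy-10,11-bis(triethylsilyloxy)bisabola-3,7(14)-diene-2,8-dione (not isolated) | C=C(C(=O)C(C(=O)O)[C@H](O[Si](CC)(CC)CC)C(C)(C)O[Si](CC)(CC)CC)[C@@H]1CC=C(C)C(=O)C1 | intermediate
17 | (6R,10S)-10,11-bis(triethylsilyloxy)bisabola-3,7(14)-diene-2,8-dione | C=C(C(=O)C[C@H](O[Si](CC)(CC)CC)C(C)(C)O[Si](CC)(CC)CC)[C@@H]1CC=C(C)C(=O)C1 | intermediate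
18 | (6R,10S)-10-hydroxy-11-(triethylsilyloxy)bisabola-3,7(14)-diene-2,8-dione | C=C(C(=O)C[C@H](O)C(C)(C)O[Si](CC)(CC)CC)[C@@H]1CC=C(C)C(=O)C1 | intermediate
19 | (6R,8S,10S)-8,10-dihydroxy-11-(triethylsilyloxy)bisabola-3,7(14)-dien-2-one | C=C([C@H](C[C@H](O)C(C)(C)O[Si](CC)(CC)CC)O)[C@@H]1CC=C(C)C(=O)C1 | intermediate
20 | (6R,8S,10S)-8-angeloyloxy-10-hydroxy-11-(triethylsilyloxy)bisabola-3,7(14)-dien-2-one | C=C([C@H](C[C@H](O)C(C)(C)O[Si](CC)(CC)CC)OC(=O)/C(C)=C\C)[C@@H]1CC=C(C)C(=O)C1 | intermediate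
21 | (6R,8S,10S)-8-angeloyloxy-10,11-bis(triethylsilyloxy)bisabola-3,7(14)-dien-2-one | C=C([C@H](C[C@H](O[Si](CC)(CC)CC)C(C)(C)O[Si](CC)(CC)CC)OC(=O)/C(C)=C\C)[C@@H]1CC=C(C)C(=O)C1 | intermediate
22 | lithium 1(2),3-dienolate of 21 (not isolated) | [Li+].C=C([C@H](C[C@H](O[Si](CC)(CC)CC)C(C)(C)O[Si](CC)(CC)CC)OC(=O)/C(C)=C\C)[C@@H]1CC=C(C)C([O-])=C1 | intermediate
23 | (6S,8S,10S)-8-angeloyloxy-1α-hydroxy-10,11-bis(triethylsilyloxy)bisabola-3,7(14)-dien-2-one | C=C([C@H](C[C@H](O[Si](CC)(CC)CC)C(C)(C)O[Si](CC)(CC)CC)OC(=O)/C(C)=C\C)[C@@H]1CC=C(C)C(=O)[C@H]1O | intermediate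
24 | 1α-trifluoromethanesulfonate of 23 (not isolated) | C=C([C@H](C[C@H](O[Si](CC)(CC)CC)C(C)(C)O[Si](CC)(CC)CC)OC(=O)/C(C)=C\C)[C@@H]1CC=C(C)C(=O)[C@H]1OS(=O)(=O)C(F)(F)F | intermediate
25 | (6S,8S,10S)-1β,8-bis(angeloyloxy)-10,11-bis(triethylsilyloxy)bisabola-3,7(14)-dien-2-one | C=C([C@H](C[C@H](O[Si](CC)(CC)CC)C(C)(C)O[Si](CC)(CC)CC)OC(=O)/C(C)=C\C)[C@@H]1CC=C(C)C(=O)[C@@H]1OC(=O)/C(C)=C\C | intermediate
26 | (6S,8S,10S)-1β,8-bis(angeloyloxy)-10,11-bis(triethylsilyloxy)bisabola-3,7(14)-dien-2β-ol | C=C([C@H](C[C@H](O[Si](CC)(CC)CC)C(C)(C)O[Si](CC)(CC)CC)OC(=O)/C(C)=C\C)[C@@H]1CC=C(C)[C@H](O)[C@@H]1OC(=O)/C(C)=C\C | intermediate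
27 | (6S,8S,10S)-1β,8-bis(angeloyloxy)-3β,4β-epoxy-10,11-bis(triethylsilyloxy)bisabol-7(14)-en-2β-ol | C=C([C@H](C[C@H](O[Si](CC)(CC)CC)C(C)(C)O[Si](CC)(CC)CC)OC(=O)/C(C)=C\C)[C@@H]1C[C@@H]2O[C@]2(C)[C@H](O)[C@@H]1OC(=O)/C(C)=C\C | intermediate
28 | (6S,8S,10S)-2β-acetoxy-1β,8-bis(angeloyloxy)-3β,4β-epoxy-10,11-bis(triethylsilyloxy)bisabol-7(14)-ene | C=C([C@H](C[C@H](O[Si](CC)(CC)CC)C(C)(C)O[Si](CC)(CC)CC)OC(=O)/C(C)=C\C)[C@@H]1C[C@@H]2O[C@]2(C)[C@H](OC(C)=O)[C@@H]1OC(=O)/C(C)=C\C | intermediate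
29 | (1R,2R,3S,4S,6S,8S,10S)-2-acetoxy-1,8-bis(angeloyloxy)-3,4-epoxybisabol-7(14)-ene-10,11-diol (CNP0221749.1) | C=C([C@H](C[C@H](O)C(C)(C)O)OC(=O)/C(C)=C\C)[C@@H]1C[C@@H]2O[C@]2(C)[C@H](OC(C)=O)[C@@H]1OC(=O)/C(C)=C\C | target

**Step count**

Total steps: 18. Longest linear sequence: 17 (steps 1–3, then 5–18, from L-malic acid); 15 from (R)-carvone.

**Steps most likely to fail, with fallbacks**

Step 7 (allylic oxidation at C8). Gem-disubstituted alkenes can instead lose the ring methine hydrogen at C6 in the ene step, and over-oxidation is possible. The fallback brings the C8 oxygen in before the C–C bond is made; it sets out from 9 (with acid 7) and comes back to the route at 17. Oxidation of chloride 9 with N-methylmorpholine N-oxide in MeCN gives the enal (R)-2-(4-methyl-5-oxocyclohex-3-en-1-yl)prop-2-enal F1. Acid 7 is alkylated with allyl bromide and K2CO3 to prop-2-en-1-yl (S)-4-methyl-3,4-bis(triethylsilyloxy)pentanoate F2. The lithium enolate of F2 (LiN(iPr)2, THF, −78 °C) adds to the aldehyde of F1 to give the aldol adduct prop-2-en-1-yl ester of 15 F3. Dess–Martin oxidation gives the β-keto ester prop-2-en-1-yl ester of 16 F4. Pd(PPh3)4 with HCO2H/Et3N removes the allyl group, and the β-keto acid 16 decarboxylates to 17.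

Step 14 (SN2 inversion at C1). The nucleophile must enter cis to the C6 side chain; elimination to a dienone/phenol or epimerisation of the α-acyloxy ketone could compete. The fallback inverts C1 by oxidation and reduction; it sets out from 23 and comes back at 28. Luche reduction of 23 gives (6S,8S,10S)-8-angeloyloxy-10,11-bis(triethylsilyloxy)bisabola-3,7(14)-diene-1α,2β-diol F5. The less hindered allylic 2-OH is acetylated (Ac2O, pyridine, 0 °C) to the 2β-acetate of that diol F6. Dess–Martin oxidation gives (6S,8S,10S)-2β-acetoxy-8-angeloyloxy-10,11-bis(triethylsilyloxy)bisabola-3,7(14)-dien-1-one F7. LiBH(s-Bu)3 at −78 °C attacks equatorially and gives the axial alcohol (6S,8S,10S)-2β-acetoxy-8-angeloyloxy-10,11-bis(triethylsilyloxy)bisabola-3,7(14)-dien-1β-ol F8. VO(acac)2/t-BuOOH epoxidation directed by this homoallylic 1β-OH gives (6S,8S,10S)-2β-acetoxy-8-angeloyloxy-3β,4β-epoxy-10,11-bis(triethylsilyloxy)bisabol-7(14)-en-1β-ol F9. Angeloylation of F9 under the step 11 conditions gives 28.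

Step 11 (chemoselective acylation of the 8-OH in a 1,3-diol). Some 10-O-acylation or acyl migration would cost material. The fallback makes C8 with the opposite configuration and installs the ester with inversion; it sets out from 18 and comes back at 20. Narasaka–Prasad reduction of 18 (Et2BOMe, NaBH4, THF/MeOH, −78 °C) gives the syn diol (6R,8R,10S)-8,10-dihydroxy-11-(triethylsilyloxy)bisabola-3,7(14)-dien-2-one F10. Mitsunobu esterification of F10 (angelic acid, PPh3, DIAD) reacts only at the unhindered allylic 8-OH and inverts it, giving 20.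

**Further compounds**

F1 | step 7 | (R)-2-(4-methyl-5-oxocyclohex-3-en-1-yl)prop-2-enal | C=C(C=O)[C@@H]1CC=C(C)C(=O)C1
F2 | step 7 | prop-2-en-1-yl (S)-4-methyl-3,4-bis(triethylsilyloxy)pentanoate | C=CCOC(=O)C[C@H](O[Si](CC)(CC)CC)C(C)(C)O[Si](CC)(CC)CC
F3 | step 7 | prop-2-en-1-yl ester of 15 (C8/C9 epimers) | C=C(C(O)C(C(=O)OCC=C)[C@H](O[Si](CC)(CC)CC)C(C)(C)O[Si](CC)(CC)CC)[C@@H]1CC=C(C)C(=O)C1
F4 | step 7 | prop-2-en-1-yl ester of 16 | C=C(C(=O)C(C(=O)OCC=C)[C@H](O[Si](CC)(CC)CC)C(C)(C)O[Si](CC)(CC)CC)[C@@H]1CC=C(C)C(=O)C1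
F5 | step 14 | (6S,8S,10S)-8-angeloyloxy-10,11-bis(triethylsilyloxy)bisabola-3,7(14)-diene-1α,2β-diol | C=C([C@H](C[C@H](O[Si](CC)(CC)CC)C(C)(C)O[Si](CC)(CC)CC)OC(=O)/C(C)=C\C)[C@@H]1CC=C(C)[C@H](O)[C@H]1O
F6 | step 14 | (6S,8S,10S)-2β-acetoxy-8-angeloyloxy-10,11-bis(triethylsilyloxy)bisabola-3,7(14)-dien-1α-ol | C=C([C@H](C[C@H](O[Si](CC)(CC)CC)C(C)(C)O[Si](CC)(CC)CC)OC(=O)/C(C)=C\C)[C@@H]1CC=C(C)[C@H](OC(C)=O)[C@H]1O
F7 | step 14 | (6S,8S,10S)-2β-acetoxy-8-angeloyloxy-10,11-bis(triethylsilyloxy)bisabola-3,7(14)-dien-1-one | C=C([C@H](C[C@H](O[Si](CC)(CC)CC)C(C)(C)O[Si](CC)(CC)CC)OC(=O)/C(C)=C\C)[C@@H]1CC=C(C)[C@H](OC(C)=O)C1=O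
F8 | step 14 | (6S,8S,10S)-2β-acetoxy-8-angeloyloxy-10,11-bis(triethylsilyloxy)bisabola-3,7(14)-dien-1β-ol | C=C([C@H](C[C@H](O[Si](CC)(CC)CC)C(C)(C)O[Si](CC)(CC)CC)OC(=O)/C(C)=C\C)[C@@H]1CC=C(C)[C@H](OC(C)=O)[C@@H]1O
F9 | step 14 | (6S,8S,10S)-2β-acetoxy-8-angeloyloxy-3β,4β-epoxy-10,11-bis(triethylsilyloxy)bisabol-7(14)-en-1β-ol | C=C([C@H](C[C@H](O[Si](CC)(CC)CC)C(C)(C)O[Si](CC)(CC)CC)OC(=O)/C(C)=C\C)[C@@H]1C[C@@H]2O[C@]2(C)[C@H](OC(C)=O)[C@@H]1O
F10 | step 11 | (6R,8R,10S)-8,10-dihydroxy-11-(triethylsilyloxy)bisabola-3,7(14)-dien-2-one | C=C([C@@H](C[C@H](O)C(C)(C)O[Si](CC)(CC)CC)O)[C@@H]1CC=C(C)C(=O)C1
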